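A slowing flask tempts us to take one pseudo-first-order constant from the first reading and carry it to the end.

in all of them: substrate 10 mM

| charge | reagent in the second phase | remark | time | volume of the second phase over the first |
|---|---|---|---|---|
| Tuesday's | 20 mM | run made earlier |  |  |
| Saturday's | 45 mM | run made earlier |  |  |
| flask | 30.0 mM |  | 4.0 min | 0.50 |

| run | time / min | target / % | substrate / % |
|---|---|---|---|
| Tuesday's | 1.00 | 20.0 | 79.8 |
| Tuesday's | 2.00 | 30.3 | 67.2 |
| Tuesday's | 3.00 | 39.4 | 58.8 |
| Tuesday's | 4.00 | 42.9 | 53.2 |
| Tuesday's | 5.00 | 47.4 | 48.2 |
| Saturday's | 0.417 | 18.6 | 82.3 |
| Saturday's | 0.667 | 26.7 | 73.2 |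
| Saturday's | 1.33 | 40.2 | 57.0 |
| Saturday's | 2.50 | 52.0 | 42.0 |
| Saturday's | 5.00 | 59.2 | 28.9 |

(standard deviation of a reading: 1 percentage point)

- in the second phase: reagent in the second phase; everything else is in the first
- charges count per volume of the first phase; a concentration in a rate is the amount of a species over the volume of its own phase; every rate counts per litre of the first phase
- the earlier runs hold the two phases in the same ratio of volumes as the flask asked about

- how much target there is at 4.0 min, in percent of the substrate charged
- part of the substrate charged that has reacted at 4.0 min

Tuesday's first reading gives substrate a constant of 0.226 min⁻¹. Scaled to this flask's reagent charge, it promises 74.2 % reacted by 4.0 min. Let n be the number of substrate lifetimes passed, the logarithm of charged over remaining substrate. The same constant promises Tuesday's run n = 1.13 at 5.00 min, but the reading gives 0.730, so the reagent's effect fades.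

A reagent lost by a step second order in itself lives a time inverse to its concentration. If that loss outruns its use on substrate, n should follow the dose, c(reagent in the second phase) at the start times t, here 7.20 M·s. We test this on Tuesday's 3.00 min and Saturday's 1.33 min, whose doses match: their substrate readings differ by 1.8 percentage points, with a scatter of 1 point on each.

Our flask's dose lies just above Saturday's at 2.50 min, where the reading gives n = 0.868. Saturday's last two readings make n grow as dose to the power 0.517. We therefore expect n = 0.897, or 59.2 % reacted. Taking off Saturday's missing balance at that reading leaves 53.2 % target. The forecast, a little lower than our reckoning, says 57 % reacted and 51 % target, on the suspicion of “Loss of reagent in a second-order side process”.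

The flask gives 58.0 % reacted and 51.6 % target, so n = 0.868 at dose 7.20 M·s.

    reagent in the reaction phase + target → over-reacted product (k = 0.0770 M⁻¹ s⁻¹)
    2 reagent in the reaction phase → self-condensation product (k = 0.210 M⁻¹ s⁻¹)
    reagent in the reaction phase ⇌ reagent in the second phase, rate k3*([reagent in the reaction phase] - [reagent in the second phase]/K3) per volume of the first phase (partition coefficient = 0.800, kL = 0.110 s⁻¹)
    substrate + reagent in the reaction phase → target (k = 0.320 M⁻¹ s⁻¹)

In this flask at 0.0440 min, the step to self-condensation product uses reagent in the reaction phase 1.8 times as fast as the step to target. By 4.0 min its turnover is 71.6 % of the substrate charged, more than the 58.0 % reacted. A run with the target step's constant doubled gives 71.0 % target at 4.0 min, far above the forecast's 51 %. Read at 6.0 min, this flask has dose 10.8 M·s, so n = 1.11 and 33.0 % substrate remaining; it holds 34.0 %.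

The earlier runs and the new flask come from a simulation with made-up constants; the scatter is artificial.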